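**Retrosynthetic overview**
- The tetrahydropyran, the spiro-aminal carbon and the bond from the pyrrolyl-CH to ring B are made last and together, by acid-mediated dehydrative condensation of a hydroxy keto-pyrrolophane with 4-methoxy-2,2'-bipyrrole; the pendant alcohol dearomatises ring B.
- The O–CH(CH3) centre comes from a catalyst-controlled reduction of a methyl ketone.
- The 12-membered ansa ring and the first stereocentre come from an enantioselective NHC-catalysed macrocyclising Stetter reaction of a 5-(ω-enonyl)pyrrole-2-carbaldehyde.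
- That aldehyde comes from nona-1,8-diene, 5-bromopyrrole-2-carbaldehyde and methyl vinyl ketone; the bipyrrole from 4-methoxy-3-pyrrolin-2-one and N-Boc-pyrrole-2-boronic acid.
- Ring order: the three pyrroles are bought in, then the macrocycle, then the tetrahydropyran with the spiro junction.

Assumption: descriptors follow the given SMILES (spiro C R; O–CH(CH3) S; CH carrying the (CH2)7 bridge S; pyrrolyl-CH S). The two antipodes of the triazolium salt are equally available, and the first run settles which one gives the (S) ring closure in step 3.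

**Step 1**
Reactants: 1 nona-1,8-diene; 2 5-bromo-1H-pyrrole-2-carbaldehyde
Product: 4 5-(non-8-en-1-yl)-1H-pyrrole-2-carbaldehyde, via 9-(non-8-en-1-yl)-9-BBN 3 (not isolated)
Conditions: 1 (4 equiv), 9-BBN (1.5 equiv), THF, 0 °C → rt; then 2 (1 equiv), PdCl2(dppf) (5 mol %), 3 M aq K3PO4, DMF, 60 °C
Reagents that add atoms: none
Why: Anti-Markovnikov hydroboration of one terminal alkene of the excess diene gives the primary alkylborane, which undergoes B-alkyl Suzuki–Miyaura coupling with the formyl-activated 2-bromopyrrole without N-protection.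

**Step 2**
Reactants: 4 5-(non-8-en-1-yl)-1H-pyrrole-2-carbaldehyde; 5 methyl vinyl ketone
Product: 6 5-[(8E)-10-oxoundec-8-en-1-yl]-1H-pyrrole-2-carbaldehyde
Conditions: 5 (5 equiv), Hoveyda–Grubbs II (3 mol %), CH2Cl2, 40 °C
Reagents that add atoms: none
Why: Olefin cross-metathesis of a terminal alkene with excess enone is E-selective, driven by loss of ethene, and tolerates the formylpyrrole.

**Step 3**
Reactants: 6 5-[(8E)-10-oxoundec-8-en-1-yl]-1H-pyrrole-2-carbaldehyde
Product: 7 (3S)-3-(2-oxopropyl)-14-azabicyclo[9.2.1]tetradeca-1(13),11-dien-2-one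
Conditions: cis-aminoindanol-derived N-C6F5 triazolium BF4 (20 mol %, the antipode that furnishes the (3S) product), KHMDS (20 mol %), toluene, 40 °C, 6 added by syringe pump over 20 h (final 2 mM)
Reagents that add atoms: none
Why: Proposed new method: an enantioselective macrocyclising intramolecular Stetter reaction, in which the carbene turns the formyl carbon into a Breslow acyl-anion equivalent that adds 1,4 to the tethered (E)-enone and closes the 12-membered 2,5-pyrrolophane irreversibly, with high dilution and a pyrrole N–H···O=C contact to the enone favouring ring closure over oligomerisation, and with the aminoindanol wall of the chosen antipode leaving the Si face of the enone β-carbon open so that the new centre is (S); the closest known reaction type is the asymmetric intramolecular Stetter reaction of aryl aldehydes with tethered enones and enoates, which so far forms five- and six-membered rings only.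

**Step 4**
Reactants: 7 (3S)-3-(2-oxopropyl)-14-azabicyclo[9.2.1]tetradeca-1(13),11-dien-2-one
Product: 8 (3S)-3-[(2S)-2-hydroxypropyl]-14-azabicyclo[9.2.1]tetradeca-1(13),11-dien-2-one
Conditions: (R)-Me-CBS (0.3 equiv), catecholborane (1.5 equiv), toluene, −78 °C; MeOH, pH 7 buffer
Reagents that add atoms: none
Why: Corey–Bakshi–Shibata reduction, in which the unhindered dialkyl methyl ketone reacts ahead of the vinylogous-amide 2-acylpyrrole ketone and the (R)-oxazaborolidine delivers hydride to the Re face (CH2R large, CH3 small) to give the (S)-carbinol under catalyst control.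

**Step 5**
Reactants: 9 4-methoxy-1,5-dihydro-2H-pyrrol-2-one (4-methoxy-3-pyrrolin-2-one)
Product: 10 tert-butyl 4-methoxy-2-oxo-2,5-dihydro-1H-pyrrole-1-carboxylate
Conditions: Boc2O (1.2 equiv), DMAP (10 mol %), MeCN, rt
Reagents that add atoms: di-tert-butyl dicarbonate, CC(C)(C)OC(=O)OC(=O)OC(C)(C)C
Why: DMAP-catalysed N-acylation (Boc protection) of the lactam, which also acidifies C5–H for the next step.

**Step 6**
Reactants: 10 tert-butyl 4-methoxy-2-oxo-2,5-dihydro-1H-pyrrole-1-carboxylate
Product: 11 tert-butyl 4-methoxy-2-{[(trifluoromethyl)sulfonyl]oxy}-1H-pyrrole-1-carboxylate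
Conditions: KHMDS (1.1 equiv), THF, −78 °C; then PhNTf2 (1.15 equiv), −78 → 0 °C
Reagents that add atoms: N-phenyl-bis(trifluoromethanesulfonimide), O=S(=O)(N(c1ccccc1)S(=O)(=O)C(F)(F)F)C(F)(F)F
Why: Deprotonation at C5 gives the aromatic 2-oxidopyrrole (dienolate), which is O-sulfonylated by the triflimide in a standard enol-triflate formation.

**Step 7**
Reactants: 11 tert-butyl 4-methoxy-2-{[(trifluoromethyl)sulfonyl]oxy}-1H-pyrrole-1-carboxylate; 12 [1-(tert-butoxycarbonyl)-1H-pyrrol-2-yl]boronic acid
Product: 14 4-methoxy-1H,1'H-2,2'-bipyrrole, via di-Boc-bipyrrole 13 (not isolated)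
Conditions: 12 (1.5 equiv), Pd(PPh3)4 (5 mol %), 2 M aq Na2CO3, DME, 80 °C; then NaOMe (0.3 equiv), MeOH, 40 °C; product kept cold under argon
Reagents that add atoms: none
Why: Suzuki–Miyaura coupling of the pyrrolyl triflate with the 2-pyrrolylboronic acid, followed by methoxide-catalysed transfer of both N-Boc groups to methanol.

**Step 8**
Reactants: 8 (3S)-3-[(2S)-2-hydroxypropyl]-14-azabicyclo[9.2.1]tetradeca-1(13),11-dien-2-one; 14 4-methoxy-1H,1'H-2,2'-bipyrrole
Product: 16 premarineosin A (spiro C R, O–CH(CH3) S, bridge-bearing CH S, pyrrolyl-CH S), via open-chain hydroxyprodigiosene 15 (not isolated)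
Conditions: 14 (1.3 equiv), TFA (2 equiv), 4 Å MS, degassed CH2Cl2, −20 °C → rt, dark; Et3N quench
Reagents that add atoms: none
Why: Acid-mediated dehydrative Friedel–Crafts-type condensation of the 2-acylpyrrole (through its cyclic hemiketal cation) with the most nucleophilic α-position of the bipyrrole gives the meso-substituted prodigiosene 15, which is twisted by its meso substituent and undergoes spiro-N,O-ketalisation (protonation at the meso carbon, alcohol onto ring-B C2); the two new centres are expected to form reversibly under control of the two existing ones, 16 being the only epimer that can hold both ansa bonds equatorial with the C–N bond axial (anomeric) on the tetrahydropyran.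

**Compound list**
1 | nona-1,8-diene | C=CCCCCCC=C | starting material
2 | 5-bromo-1H-pyrrole-2-carbaldehyde | O=Cc1ccc(Br)[nH]1 | starting material
3 | 9-(non-8-en-1-yl)-9-borabicyclo[3.3.1]nonane | C=CCCCCCCCB1C2CCCC1CCC2 | intermediate
4 | 5-(non-8-en-1-yl)-1H-pyrrole-2-carbaldehyde | C=CCCCCCCCc1ccc(C=O)[nH]1 | intermediate
5 | methyl vinyl ketone (but-3-en-2-one) | CC(=O)C=C | starting material
6 | 5-[(8E)-10-oxoundec-8-en-1-yl]-1H-pyrrole-2-carbaldehyde | CC(=O)/C=C/CCCCCCCc1ccc(C=O)[nH]1 | intermediate
7 | (3S)-3-(2-oxopropyl)-14-azabicyclo[9.2.1]tetradeca-1(13),11-dien-2-one | CC(=O)C[C@@H]1CCCCCCCc2ccc([nH]2)C1=O | intermediate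
8 | (3S)-3-[(2S)-2-hydroxypropyl]-14-azabicyclo[9.2.1]tetradeca-1(13),11-dien-2-one | C[C@H](O)C[C@@H]1CCCCCCCc2ccc([nH]2)C1=O | intermediate
9 | 4-methoxy-1,5-dihydro-2H-pyrrol-2-one | COC1=CC(=O)NC1 | starting material
10 | tert-butyl 4-methoxy-2-oxo-2,5-dihydro-1H-pyrrole-1-carboxylate | COC1=CC(=O)N(C(=O)OC(C)(C)C)C1 | intermediate
11 | tert-butyl 4-methoxy-2-{[(trifluoromethyl)sulfonyl]oxy}-1H-pyrrole-1-carboxylate | COc1cn(C(=O)OC(C)(C)C)c(OS(=O)(=O)C(F)(F)F)c1 | intermediate
12 | [1-(tert-butoxycarbonyl)-1H-pyrrol-2-yl]boronic acid | CC(C)(C)OC(=O)n1cccc1B(O)O | starting material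
13 | di-tert-butyl 4-methoxy-1H,1'H-[2,2'-bipyrrole]-1,1'-dicarboxylate | COc1cn(C(=O)OC(C)(C)C)c(-c2cccn2C(=O)OC(C)(C)C)c1 | intermediate
14 | 4-methoxy-1H,1'H-2,2'-bipyrrole | COc1c[nH]c(-c2ccc[nH]2)c1 | intermediate
15 | (2S)-1-{(2Z,3S)-2-[3-methoxy-5-(1H-pyrrol-2-yl)-2H-pyrrol-2-ylidene]-14-azabicyclo[9.2.1]tetradeca-1(13),11-dien-3-yl}propan-2-ol | C[C@H](O)C[C@@H]1CCCCCCCc2ccc([nH]2)/C1=C3\N=C(c4ccc[nH]4)C=C3OC | intermediate
16 | premarineosin A | COC1=CC(c2ccc[nH]2)=N[C@]12O[C@@H](C)C[C@@H]1CCCCCCCc3ccc([nH]3)[C@H]12 | target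

**Totals**
Total step count: 8. Longest linear sequence: 5 (steps 1, 2, 3, 4, 8); the bipyrrole branch is steps 5–7.

**Steps most likely to fail**

Step 3 (new macro-Stetter). Risks are slow Breslow formation from the electron-rich N–H formylpyrrole, oligomerisation or benzoin coupling, and an unproven level of induction in a 12-membered closure. The fallback uses the established acyl-radical macrocyclisation; it sets out from 6 and comes back at 8. Pinnick oxidation of 6 (NaClO2, NaH2PO4, 2-methyl-2-butene, t-BuOH/H2O) gives 5-[(8E)-10-oxoundec-8-en-1-yl]-1H-pyrrole-2-carboxylic acid F1. N-(Phenylseleno)phthalimide/Bu3P converts this into Se-phenyl 5-[(8E)-10-oxoundec-8-en-1-yl]-1H-pyrrole-2-carboselenoate F2. Slow addition of Bu3SnH/AIBN (benzene, 80 °C, 2 mM) generates the pyrrole-2-carbonyl radical, which adds to the enone β-carbon and gives 7 as the racemate, that is, together with (3R)-3-(2-oxopropyl)-14-azabicyclo[9.2.1]tetradeca-1(13),11-dien-2-one F3. Step 4 is then run on the racemate: the (R)-CBS reduction turns it into 8 and (3R)-3-[(2S)-2-hydroxypropyl]-14-azabicyclo[9.2.1]tetradeca-1(13),11-dien-2-one F4, which are diastereomers and are separated on silica. F4 is recycled by DBU epimerisation at C3 (α to the ring ketone) and re-separation.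

Step 8 (condensation and spirocyclisation). Risks are epimerisation at C3 through the cyclic enol ether of the hemiketal cation, acid-induced decomposition of the electron-rich bipyrrole, and formation of the wrong spiro/CH epimer. The fallback separates chromophore assembly from ring closure; it sets out from 8 and comes back at 15, which is then closed to 16. TBSOTf/2,6-lutidine gives (3S)-3-[(2S)-2-(tert-butyldimethylsilyloxy)propyl]-14-azabicyclo[9.2.1]tetradeca-1(13),11-dien-2-one F7, which cannot form the cyclic enol ether. Standard POCl3-mediated acylpyrrole/pyrrole condensation with 14 (CH2Cl2, 0 °C → rt, NaHCO3 work-up) gives the O-TBS ether of 15 F8. Buffered TBAF/AcOH releases 15, which is cyclised in a separate operation at low temperature with a catalytic phosphoric acid diester (achiral or chiral) so that the spiro and CH centres can be tuned independently of the condensation.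

Step 4 (CBS reduction). Risks are modest facial selectivity for a CH3/CH2R dialkyl ketone and some reduction of the acylpyrrole ketone. The fallback replaces catalyst control by enzymatic sorting of the carbinol epimers; it sets out from 7 and comes back at 8. NaBH4 (MeOH, −40 °C) reduces only the methyl ketone and gives 8 together with (3S)-3-[(2R)-2-hydroxypropyl]-14-azabicyclo[9.2.1]tetradeca-1(13),11-dien-2-one F5. Candida antarctica lipase B with vinyl acetate (MTBE, rt) acetylates only the (R)-carbinol, to (2R)-1-[(3S)-2-oxo-14-azabicyclo[9.2.1]tetradeca-1(13),11-dien-3-yl]propan-2-yl acetate F6, and 8 is recovered unchanged by chromatography.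

**Further compounds**
F1 | step 3 | 5-[(8E)-10-oxoundec-8-en-1-yl]-1H-pyrrole-2-carboxylic acid | CC(=O)/C=C/CCCCCCCc1ccc(C(=O)O)[nH]1
F2 | step 3 | Se-phenyl 5-[(8E)-10-oxoundec-8-en-1-yl]-1H-pyrrole-2-carboselenoate | CC(=O)/C=C/CCCCCCCc1ccc(C(=O)[Se]c2ccccc2)[nH]1
F3 | step 3 | (3R)-3-(2-oxopropyl)-14-azabicyclo[9.2.1]tetradeca-1(13),11-dien-2-one | CC(=O)C[C@H]1CCCCCCCc2ccc([nH]2)C1=O
F4 | step 3 | (3R)-3-[(2S)-2-hydroxypropyl]-14-azabicyclo[9.2.1]tetradeca-1(13),11-dien-2-one | C[C@H](O)C[C@H]1CCCCCCCc2ccc([nH]2)C1=O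
F5 | step 4 | (3S)-3-[(2R)-2-hydroxypropyl]-14-azabicyclo[9.2.1]tetradeca-1(13),11-dien-2-one | C[C@@H](O)C[C@@H]1CCCCCCCc2ccc([nH]2)C1=O
F6 | step 4 | (2R)-1-[(3S)-2-oxo-14-azabicyclo[9.2.1]tetradeca-1(13),11-dien-3-yl]propan-2-yl acetate | C[C@@H](OC(C)=O)C[C@@H]1CCCCCCCc2ccc([nH]2)C1=O
F7 | step 8 | (3S)-3-[(2S)-2-(tert-butyldimethylsilyloxy)propyl]-14-azabicyclo[9.2.1]tetradeca-1(13),11-dien-2-one | C[C@H](O[Si](C)(C)C(C)(C)C)C[C@@H]1CCCCCCCc2ccc([nH]2)C1=O
F8 | step 8 | O-tert-butyldimethylsilyl ether of 15 | C[C@H](O[Si](C)(C)C(C)(C)C)C[C@@H]1CCCCCCCc2ccc([nH]2)/C1=C3\N=C(c4ccc[nH]4)C=C3OC
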